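- Neither run shows the catalyst, so its forms cannot be counted. Under discussion are Qd taking up Qb to give Qe and Qc, Qe turning Qa into Qf and going back to Qd, and two Qe pairing to Qg. What can be read is how the pace of Qf answers to scale.

all flasks: Qd 2.4 mol%
- beta: Qa 0.050 M; Qb 1.1 equiv; the very flask that is asked about, followed so far
- delta: Qa 0.10 M; Qb 1.1 equiv; run made earlier
- flask: Qa 0.050 M; Qb 1.10 equiv; volume of the second phase over the first 1.0

| run | time / min | Qf / % | Qa / % |
|---|---|---|---|
| beta | 0.667 | 1.7 | 97.9 |
| beta | 2.00 | 5.1 | 95.2 |
| beta | 3.00 | 8.5 | 92.2 |
| beta | 5.00 | 14.7 | 85.4 |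
| delta | 1.00 | 5.3 | 94.6 |
| delta | 2.00 | 10.2 | 90.3 |
| delta | 3.00 | 14.6 | 85.0 |
| delta | 4.00 | 18.8 | 82.4 |

(readings scatter by 0.5 percentage points)

- in the second phase: Qb, Qc; everything else is in the first
- charges count per volume of the first phase; a concentration in a rate is the amount of a species over the volume of its own phase; every rate counts per litre of the first phase
- the numbers in the tables scatter by 0.5 percentage points (one standard deviation)
- steps under discussion: Qd + Qb <-> Qe + Qc; Qa + Qe -> Qf + Qd; 2 Qe <-> Qg
- the earlier runs hold the two phases in the same ratio of volumes as the flask asked about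

1. apparent order in Qb when 20% of the Qa are converted (percent change of the rate of making Qf for one percent more Qb charged)
2. factor on the rate of making Qf when 20% of the Qa are converted if Qb is charged twice over

- The pseudo-first-order constant, the fraction of Qa going per minute, reads 0.0318 min⁻¹ in the beta run (Qf 14.7% at 5.00 min) and 0.0521 min⁻¹ in the delta run (Qf 18.8% at 4.00 min).
- The delta run has every charge at twice those of the beta run, so at equal conversion Qb stands to Qc as before, and the exchange, which weighs one against the other, leaves Qe to Qd in the same proportion. The pairing balance sets the square of Qe against Qg, so it shifts with scale.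
- The scale exponent reads 0.711: the power of the catalyst charge that this constant follows. It stands below one, and the forecast reads about 0.8 for the same thing.
- This reckoning commits to a factor 0.611 on the time to 20% with twice the Qd. The exponent was read with every charge doubled, so this is an estimate for Qd doubled by itself. It does not reach the order in Qb, since at equal conversion Qb stood to Qc alike in the two runs.
- The hunch of a weak response to Qb stands in the forecast: order 0.16 (0.03 to 0.45) and factor 1.1 (1.02 to 1.35), with the remark “K is poorly determined, so the upper bounds are wide”.
- The flask gives an order of 0.45 in Qb, 2.81 times the forecast's value, and a factor 1.25 for doubled Qb, inside the forecast's range.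

    Qd + Qb ⇌ Qe + Qc (K = 0.480, k = 79.0 M⁻¹ min⁻¹)
    Qa + Qe → Qf + Qd (k = 63.0 M⁻¹ min⁻¹)
    2 Qe ⇌ Qg, settled at all times (K = 580 M⁻¹)

- At 7.60 min, with 20% of the Qa converted, Qg holds 18.8% of the catalyst in this flask. The scale exponent's factor 0.611, applied to those 7.60 min, gives 4.64 min with twice the Qd, and the simulated run with twice the Qd has a factor 0.593, which is 4.51 min.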